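## The problem

Isocycloheterophyllin (20) is a pentacyclic flavone with no stereocentre, so the difficulty lies in regiochemistry and in the order in which fragile groups appear. Ring C is flanked by a fully substituted phloroglucinol ring A (free 5-hydroxyl, prenyl on C6, a 2,2-dimethylpyran fused through O7 and C8) and by a 2',4',5'-trioxygenated ring B. The 2'-oxygen of ring B is tied back to C3 through a seven-membered oxepine (C2, C3, CH2, C(=CMe2), O, C2', C1'). On ring A, three different groups must go to O5/C6, O7 and C8, although C6 and C8 are electronically almost alike; on ring B, one of three phenolic oxygens must be singled out for ring closure. The oxepine contains an aryl enol ether with an exocyclic isopropylidene that acid hydrolyses or isomerises, the prenyl group cyclises onto its neighbouring phenols under acid, and the free catechol is oxidised in base or by oxidants, so the closing steps must be neutral and non-oxidising. The feature that opens the route is ring C itself: C2 carries ring B and C3 an sp3 CH2 (the pattern of an aryl–alkyl alkyne), while C4=O and O1 are ortho on ring A (a salicylaldehyde). The phloroglucinol-derived salicylaldehyde has two equivalent ortho hydroxyls, so ring C can be made from two simple fragments without ambiguity on ring A, and the second hydroxyl is left as the 5-hydroxyl.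

## Retrosynthesis

**Catechol release (20 from 19).** The two catechol O–Si bonds are cut last. Triisopropylsilyl ethers are chosen because fluoride buffered with acetic acid is the only deprotection that leaves the enol ether, the prenyl group, the chromene and the catechol untouched. Precursor 19 differs from the target only in these two ethers.

**Pyran ring (19 from 17 and 18).** The O7–CMe2 and C8–CH bonds are cut, giving 5,7-dihydroxy compound 17 and 3-methylbut-2-enal (18). The neighbouring option, a 7-O-propargyl ether and its thermal rearrangement, costs one step more. Either way the cut is only safe once C6 is occupied, because then C8 is the single free ring A carbon. The forward reaction must condense at C8 and close onto O7 in the presence of the chelated 5-hydroxyl and the silyl ethers.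

**Oxepine (17 from 16).** The O–C(vinyl) bond is cut to give the 2'-phenol and a tetrasubstituted vinyl bromide in 16. A ketone-dehydration route to the enol ether would favour the endocyclic, chromone-conjugated isomer. The vinyl bromide fixes the double bond in the exocyclic position because the C=C is never touched. The forward reaction is an intramolecular copper-catalysed O-vinylation forming a seven-membered ring.

**C6 prenyl (16 from 15, 14, 13, and 11 with 12).** Compound 16 comes from 15 by removing both methoxymethyl groups with acid, at a point where no enol ether exists yet. The C6–CH2 bond of 15 is cut back to the 5-O-(1,1-dimethylallyl) ether 14, made from propargyl ether 13 by semi-hydrogenation, and 13 comes from 5-hydroxyflavone 11 and 3-chloro-3-methylbut-1-yne (12). Direct C-prenylation would not distinguish C6 from C8; the [3,3] shift from O5 can only reach C6. This requires O7 to be masked and O5 to be the only free hydroxyl, which is exactly what the ring C construction delivers.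

**Ring C (11 from 2 and 10).** The C3–C4 and O1–C2 bonds are cut together, giving symmetric salicylaldehyde 2 and aryl–alkyl alkyne 10. This removes one ring and two bonds in one step and separates the molecule into a ring A fragment and a ring B fragment that already carries the oxepine handle. A stepwise diketone route would form the same bonds over several steps. The forward reaction must insert the alkyne with the aryl carbon towards oxygen and must leave the vinyl bromide alone. Methoxymethyl is used on O2' and O7 because it is small next to the alkyne, inert to base, heat and the metal, and removable separately from the silyl ethers.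

**Fragments (10 from 6 and 9; 6 from 5, 4, 3; 9 from 7; 2 from 1).** The propargylic C–C bond of 10 is cut to terminal alkyne 6 and allylic bromide 9, which comes from bromine addition to 3-methylbuta-1,2-diene (7) through the tertiary dibromide 8. Alkyne 6 is the one-carbon homologue of aldehyde 5, obtained from 2,4,5-trihydroxybenzaldehyde (3) by silylation of the two unchelated hydroxyls (4) and acetal protection of the chelated one. Aldehyde 2 is the 4-O-methoxymethyl ether of 2,4,6-trihydroxybenzaldehyde (1).

## Roads not taken

**Alternative 1:** Here the O–C2' bond of the oxepine is cut, and ring B is carried as a simple 3,4-dihydroxyphenyl group. In the forward step Ag2O would oxidise the catechol of the secondary allylic alcohol A2 to its ortho-quinone. The side-chain hydroxyl would then add at C2' in a conjugate sense and re-aromatisation would give the racemic isopropenyl ether A1.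
- Merits: ring B needs no protecting groups, the 2'-oxygen is created by the ring closure instead of being bought, and the quinone can only accept the tethered oxygen at C2'.
- Weak points: A1 is an allyl ether with an sp3 stereocentre that is made only to be destroyed. Moving its 1,1-disubstituted double bond into a tetrasubstituted enol ether is a difficult isomerisation beside a prenyl group, a chromene and free phenols. The oxidant also meets an electron-rich ring A and a chromene.
- Comparison: this road is shorter in protecting-group operations and avoids a metal-catalysed coupling at a hindered vinyl bromide. The chosen plan answers with an enol ether whose double-bond position is fixed by the bromide and with a catechol that stays silylated until the last step.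

**Alternative 2:** Here the O1–C8a bond is cut, so ring C is closed last. The enol oxygen of the bromo-diketone A4 (a 4-aroyl benzoxepinone with a fully substituted bromoarene ring A) would be coupled to C8a–Br with CuI, a diamine and Cs2CO3, giving the tris(triisopropylsilyl) ether A3.
- Merits: ring A arrives complete, so nothing but desilylation follows the ring closure, and the regiochemistry of ring C is fixed by construction.
- Weak points: the hexasubstituted bromoarene needs a long synthesis of its own. Acylation of the benzoxepinone by a doubly ortho-substituted aroyl unit is hindered. The acid-sensitive enol ether has to be carried through the whole sequence. Oxidative addition must occur at a C–Br bond flanked by two substituents.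
- Comparison: this road is better after the key step (one step against seven). The chosen plan makes two bonds in its key step from fragments that are each three or four steps from commercial phenols.

**Alternative 3:** Here ring A is built by benzannulation. Heating 3-ethoxycyclobut-2-en-1-one A6 with the prenyl siloxyalkyne A7 would give, through a vinylketene, [2+2] addition, ring opening and six-electron closure, the phenol A5.
- Merits: every ring A oxygen in A5 is differentiated from the start, and the prenyl group is placed on C6 without any rearrangement. This is a real advantage over the three steps and the difficult alkylation of a chelated phenol that the chosen plan spends there.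
- Weak points: the step solves ring A only. Ring C, the oxepine and the pyran remain to be made. The ethyl ether on the future O1 must be cleaved under conditions that threaten the prenyl group and the silyl ether. An acyl group must still be placed between two oxygens in competition with the other free position.
- Comparison: this road wins on ring A regiochemistry. The chosen plan buys ring A from the shelf and puts its main step into the bonds that join the two halves.

Key step: step 7

Assumption: compounds 1, 3, 7, 12 and 18 are taken as commercial, and all electron-rich phenols are handled under argon.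

## Route

Step 1
Reactants: 1 2,4,6-trihydroxybenzaldehyde
Product: 2 2,6-dihydroxy-4-(methoxymethoxy)benzaldehyde
Conditions: MOMCl (1.0 equiv), i-Pr2NEt (1.1 equiv), THF, 0 °C
Reagents that add atoms: chloromethyl methyl ether (MOMCl), COCCl
Why: Selective phenol O-alkylation (acetal formation); the 4-hydroxyl is the most acidic and the only one not hydrogen-bonded to the formyl group, so one equivalent of electrophile should be taken up there and the aldehyde stays symmetric.

Step 2
Reactants: 3 2,4,5-trihydroxybenzaldehyde
Product: 4 2-hydroxy-4,5-bis(triisopropylsilyloxy)benzaldehyde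
Conditions: TIPSCl (2.2 equiv), imidazole, DMF, 0 °C to rt, argon
Reagents that add atoms: triisopropylsilyl chloride (TIPSCl), CC(C)[Si](Cl)(C(C)C)C(C)C
Why: Phenol silylation; the bulky chloride should react at the two unchelated hydroxyls and leave the 2-hydroxyl, which is hydrogen-bonded to the aldehyde, free.

Step 3
Reactants: 4 2-hydroxy-4,5-bis(triisopropylsilyloxy)benzaldehyde
Product: 5 2-(methoxymethoxy)-4,5-bis(triisopropylsilyloxy)benzaldehyde
Conditions: MOMCl (2 equiv), i-Pr2NEt (3 equiv), CH2Cl2, 0 to 40 °C
Reagents that add atoms: chloromethyl methyl ether (MOMCl), COCCl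
Why: Standard acetal protection of a salicylaldehyde hydroxyl; excess reagent and mild warming overcome the hydrogen bond, and the silyl ethers are inert to the amine base.

Step 4
Reactants: 5 2-(methoxymethoxy)-4,5-bis(triisopropylsilyloxy)benzaldehyde
Product: 6 1-ethynyl-2-(methoxymethoxy)-4,5-bis(triisopropylsilyloxy)benzene
Conditions: TMSCHN2 (1.2 equiv), LiN(i-Pr)2 (LDA, 1.2 equiv), THF, −78 °C to rt
Reagents that add atoms: trimethylsilyldiazomethane (TMSCHN2), C[Si](C)(C)C=[N+]=[N-]
Why: Colvin rearrangement: the lithiated diazo compound adds to the aryl aldehyde, Peterson elimination gives a diazoalkene, and loss of N2 with a 1,2-shift in the alkylidene carbene gives the terminal alkyne; no protic base is present, so aryl silyl ethers and the acetal should survive.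

Step 5
Reactants: 7 3-methylbuta-1,2-diene
Product: 9 1,2-dibromo-3-methylbut-2-ene, via 2,3-dibromo-3-methylbut-1-ene 8 (not isolated)
Conditions: Br2 (1.0 equiv), CH2Cl2, −78 °C to rt, dark
Reagents that add atoms: bromine, BrBr
Why: Electrophilic bromination of the allene at its central carbon across the more substituted double bond gives the tertiary allylic dibromide 8, which should transpose on warming to the more stable primary bromide 9 with a tetrasubstituted alkene; any remaining 8 would give the same enyne in step 6 by SN2' attack.

Step 6
Reactants: 6 1-ethynyl-2-(methoxymethoxy)-4,5-bis(triisopropylsilyloxy)benzene; 9 1,2-dibromo-3-methylbut-2-ene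
Product: 10 1-(4-bromo-5-methylhex-4-en-1-yn-1-yl)-2-(methoxymethoxy)-4,5-bis(triisopropylsilyloxy)benzene
Conditions: CuI (20 mol%), K2CO3 (1.5 equiv), n-Bu4NBr (10 mol%), DMF, rt, argon
Reagents that add atoms: none
Why: Copper-catalysed coupling of a terminal alkyne with an allylic bromide (copper acetylide, substitution at the primary allylic carbon) is a standard route to skipped enynes; the vinylic C–Br bond does not react with the acetylide at room temperature, and the weak base limits isomerisation of the doubly activated CH2.

Step 7
Reactants: 2 2,6-dihydroxy-4-(methoxymethoxy)benzaldehyde; 10 1-(4-bromo-5-methylhex-4-en-1-yn-1-yl)-2-(methoxymethoxy)-4,5-bis(triisopropylsilyloxy)benzene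
Product: 11 3-(2-bromo-3-methylbut-2-en-1-yl)-5-hydroxy-7-(methoxymethoxy)-2-[2-(methoxymethoxy)-4,5-bis(triisopropylsilyloxy)phenyl]-4H-chromen-4-one
Conditions: [(C5Me5)RhCl2]2 (2.5 mol%), Cu(OAc)2·H2O (2.1 equiv), o-xylene, 120 °C, argon; 2 in slight excess
Reagents that add atoms: none
Why: This is the rhodium-catalysed oxidative coupling of salicylaldehydes with internal alkynes to 2,3-disubstituted chromones, with Cu(OAc)2 as terminal oxidant. A phenoxide of 2 binds trivalent rhodium and directs metalation of the formyl C–H bond to a five-membered acyl rhodacycle. Alkyne 10 inserts into the acyl–rhodium bond, and C–O reductive elimination from the seven-membered oxa-rhodacycle closes the six-membered ring C, forming C3–C4 and O1–C2 in one operation. Cu(OAc)2 then returns monovalent rhodium to the trivalent state. The selectivity needed is the orientation of insertion: rhodium should end on the aryl-bearing carbon, which the electron-rich ring B stabilises and the small ortho acetal oxygen can assist, so the acyl carbon bonds to the CH2-bearing carbon and the aryl-bearing carbon becomes C2. Aldehyde 2 is symmetric, so either ortho hydroxyl gives the same product and the other remains as the chelated 5-hydroxyl. The tetrasubstituted vinyl bromide should be a spectator, because monovalent rhodium is reoxidised faster than it can add to a hindered C–Br bond. No stereocentre is formed.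

Step 8
Reactants: 11 3-(2-bromo-3-methylbut-2-en-1-yl)-5-hydroxy-7-(methoxymethoxy)-2-[2-(methoxymethoxy)-4,5-bis(triisopropylsilyloxy)phenyl]-4H-chromen-4-one; 12 3-chloro-3-methylbut-1-yne
Product: 13 3-(2-bromo-3-methylbut-2-en-1-yl)-7-(methoxymethoxy)-2-[2-(methoxymethoxy)-4,5-bis(triisopropylsilyloxy)phenyl]-5-[(2-methylbut-3-yn-2-yl)oxy]-4H-chromen-4-one
Conditions: DBU (2 equiv), CuCl2·2H2O (1 mol%), MeCN, 0 °C to rt
Reagents that add atoms: none
Why: Copper-catalysed O-propargylation of a phenol with a tertiary propargylic chloride (through a copper-bound allenylidene-type electrophile) works on hindered phenols; DBU fully deprotonates the chelated 5-hydroxyl, which is the only free hydroxyl in 11.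

Step 9
Reactants: 13 the 5-O-(2-methylbut-3-yn-2-yl) ether from step 8
Product: 14 3-(2-bromo-3-methylbut-2-en-1-yl)-7-(methoxymethoxy)-2-[2-(methoxymethoxy)-4,5-bis(triisopropylsilyloxy)phenyl]-5-[(2-methylbut-3-en-2-yl)oxy]-4H-chromen-4-one
Conditions: H2 (1 atm), Pd/CaCO3 poisoned with Pb(OAc)2 (Lindlar catalyst), quinoline, EtOAc, rt
Reagents that add atoms: none
Why: Lindlar semi-hydrogenation stops at the alkene for a terminal alkyne; the poisoned catalyst should leave the tetrasubstituted vinyl bromide and the chromone double bond untouched.

Step 10
Reactants: 14 the 5-O-(2-methylbut-3-en-2-yl) ether from step 9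
Product: 15 3-(2-bromo-3-methylbut-2-en-1-yl)-5-hydroxy-7-(methoxymethoxy)-2-[2-(methoxymethoxy)-4,5-bis(triisopropylsilyloxy)phenyl]-6-(3-methylbut-2-en-1-yl)-4H-chromen-4-one
Conditions: xylenes, 130 °C, argon
Reagents that add atoms: none
Why: Aromatic Claisen rearrangement of a 1,1-dimethylallyl aryl ether: the [3,3] shift can only reach C6 (the other ortho carbon is the ring fusion C4a), allyl inversion turns the tertiary ether into the linear prenyl group, and tautomerisation restores the chelated 5-hydroxyl.

Step 11
Reactants: 15 the 6-prenyl-5-hydroxyflavone bis(methoxymethyl) ether from step 10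
Product: 16 3-(2-bromo-3-methylbut-2-en-1-yl)-5,7-dihydroxy-2-[2-hydroxy-4,5-bis(triisopropylsilyloxy)phenyl]-6-(3-methylbut-2-en-1-yl)-4H-chromen-4-one
Conditions: 3 M aq. HCl, MeOH/THF, 40 °C
Reagents that add atoms: none
Why: Acid-catalysed acetal exchange removes both methoxymethyl ethers; aryl triisopropylsilyl ethers are stable to dilute methanolic acid, and this deprotection is routine in the presence of aryl prenyl groups; no enol ether is present yet.

Step 12
Reactants: 16 the 5,7,2'-triol vinyl bromide from step 11
Product: 17 the oxepine-closed 5,7-dihydroxy-6-prenylflavone 4',5'-bis(triisopropylsilyl) ether, in which O2' is bonded to the former C–Br carbon (ring C2–C3–CH2–C(=CMe2)–O–C2'–C1')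
Conditions: CuI (20 mol%), N,N-dimethylglycine (40 mol%), Cs2CO3 (3.5 equiv), dioxane, 90 °C, argon
Reagents that add atoms: none
Why: Ullmann-type copper-catalysed intramolecular O-vinylation of a phenol by a vinyl bromide; only the 2'-phenoxide can reach the C–Br carbon, the seven-membered ring closes with the double bond left exocyclic, and the C=C is not touched so its position is fixed.

Step 13
Reactants: 17 the oxepine-closed 5,7-dihydroxy-6-prenylflavone bis(silyl) ether; 18 3-methylbut-2-enal
Product: 19 isocycloheterophyllin 4',5'-bis(triisopropylsilyl) ether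
Conditions: ethylenediammonium diacetate (20 mol%), xylenes, 130 °C
Reagents that add atoms: none
Why: Formal [3+3] chromene annulation known for resorcinol-type phenols: amine-salt-catalysed condensation of the enal at C8 (the only unsubstituted ring A carbon) gives an ortho-quinone methide, which closes onto O7 by 6π-oxa-electrocyclisation; C6 is blocked, so no regioisomer can form.

Step 14
Reactants: 19 isocycloheterophyllin 4',5'-bis(triisopropylsilyl) ether
Product: 20 isocycloheterophyllin
Conditions: n-Bu4NF (2.5 equiv), AcOH (2.5 equiv), THF, 0 °C, argon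
Reagents that add atoms: none
Why: Fluoride cleavage of aryl silyl ethers; acetic acid buffers the phenoxides so that the catechol is not exposed to base and air, and the medium is too weakly acidic to hydrolyse the enol ether or cyclise the prenyl group.

## Compound list

1 | 2,4,6-trihydroxybenzaldehyde | O=Cc1c(O)cc(O)cc1O | starting material
2 | 2,6-dihydroxy-4-(methoxymethoxy)benzaldehyde | O=Cc1c(O)cc(OCOC)cc1O | intermediate
3 | 2,4,5-trihydroxybenzaldehyde | O=Cc1cc(O)c(O)cc1O | starting material
4 | 2-hydroxy-4,5-bis(triisopropylsilyloxy)benzaldehyde | O=Cc1cc(O[Si](C(C)C)(C(C)C)C(C)C)c(O[Si](C(C)C)(C(C)C)C(C)C)cc1O | intermediate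
5 | 2-(methoxymethoxy)-4,5-bis(triisopropylsilyloxy)benzaldehyde | O=Cc1cc(O[Si](C(C)C)(C(C)C)C(C)C)c(O[Si](C(C)C)(C(C)C)C(C)C)cc1OCOC | intermediate
6 | 1-ethynyl-2-(methoxymethoxy)-4,5-bis(triisopropylsilyloxy)benzene | C#Cc1cc(O[Si](C(C)C)(C(C)C)C(C)C)c(O[Si](C(C)C)(C(C)C)C(C)C)cc1OCOC | intermediate
7 | 3-methylbuta-1,2-diene | CC(C)=C=C | starting material
8 | 2,3-dibromo-3-methylbut-1-ene | CC(C)(Br)C(Br)=C | intermediate (not isolated)
9 | 1,2-dibromo-3-methylbut-2-ene | CC(C)=C(Br)CBr | intermediate
10 | 1-(4-bromo-5-methylhex-4-en-1-yn-1-yl)-2-(methoxymethoxy)-4,5-bis(triisopropylsilyloxy)benzene | CC(C)=C(Br)CC#Cc1cc(O[Si](C(C)C)(C(C)C)C(C)C)c(O[Si](C(C)C)(C(C)C)C(C)C)cc1OCOC | intermediate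
11 | 3-(2-bromo-3-methylbut-2-en-1-yl)-5-hydroxy-7-(methoxymethoxy)-2-[2-(methoxymethoxy)-4,5-bis(triisopropylsilyloxy)phenyl]-4H-chromen-4-one | O=c1c(CC(Br)=C(C)C)c(-c2cc(O[Si](C(C)C)(C(C)C)C(C)C)c(O[Si](C(C)C)(C(C)C)C(C)C)cc2OCOC)oc2cc(OCOC)cc(O)c12 | intermediate
12 | 3-chloro-3-methylbut-1-yne | CC(C)(Cl)C#C | starting material
13 | 5-O-(2-methylbut-3-yn-2-yl) ether of 11 | O=c1c(CC(Br)=C(C)C)c(-c2cc(O[Si](C(C)C)(C(C)C)C(C)C)c(O[Si](C(C)C)(C(C)C)C(C)C)cc2OCOC)oc2cc(OCOC)cc(OC(C)(C)C#C)c12 | intermediate
14 | 5-O-(2-methylbut-3-en-2-yl) ether of 11 | O=c1c(CC(Br)=C(C)C)c(-c2cc(O[Si](C(C)C)(C(C)C)C(C)C)c(O[Si](C(C)C)(C(C)C)C(C)C)cc2OCOC)oc2cc(OCOC)cc(OC(C)(C)C=C)c12 | intermediate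
15 | 3-(2-bromo-3-methylbut-2-en-1-yl)-5-hydroxy-7-(methoxymethoxy)-2-[2-(methoxymethoxy)-4,5-bis(triisopropylsilyloxy)phenyl]-6-(3-methylbut-2-en-1-yl)-4H-chromen-4-one | O=c1c(CC(Br)=C(C)C)c(-c2cc(O[Si](C(C)C)(C(C)C)C(C)C)c(O[Si](C(C)C)(C(C)C)C(C)C)cc2OCOC)oc2cc(OCOC)c(CC=C(C)C)c(O)c12 | intermediate
16 | 3-(2-bromo-3-methylbut-2-en-1-yl)-5,7-dihydroxy-2-[2-hydroxy-4,5-bis(triisopropylsilyloxy)phenyl]-6-(3-methylbut-2-en-1-yl)-4H-chromen-4-one | O=c1c(CC(Br)=C(C)C)c(-c2cc(O[Si](C(C)C)(C(C)C)C(C)C)c(O[Si](C(C)C)(C(C)C)C(C)C)cc2O)oc2cc(O)c(CC=C(C)C)c(O)c12 | intermediate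
17 | oxepine-closed 5,7-dihydroxy-6-prenylflavone 4',5'-bis(triisopropylsilyl) ether (isocycloheterophyllin skeleton without the pyran ring) | CC(C)=CCc1c(O)cc2oc3c(c(=O)c2c1O)CC(=C(C)C)Oc1cc(O[Si](C(C)C)(C(C)C)C(C)C)c(O[Si](C(C)C)(C(C)C)C(C)C)cc1-3 | intermediate
18 | 3-methylbut-2-enal | CC(C)=CC=O | starting material
19 | isocycloheterophyllin 4',5'-bis(triisopropylsilyl) ether | CC(C)=CCc1c2c(c3oc4c(c(=O)c3c1O)CC(=C(C)C)Oc1cc(O[Si](C(C)C)(C(C)C)C(C)C)c(O[Si](C(C)C)(C(C)C)C(C)C)cc1-4)C=CC(C)(C)O2 | intermediate
20 | isocycloheterophyllin | CC(C)=CCc1c2c(c3oc4c(c(=O)c3c1O)CC(=C(C)C)Oc1cc(O)c(O)cc1-4)C=CC(C)(C)O2 | target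

## Step count and risks

Total: 14 steps. Longest linear sequence: 12 steps (steps 2, 3, 4, 6, 7, 8, 9, 10, 11, 12, 13, 14 from compound 3).

**Step 7 (key step).** The most likely failure is insertion of the alkyne in the wrong orientation, or not at all, because the ortho-substituted aryl group is hindered next to rhodium. A second risk is base-induced migration of the doubly activated propargylic CH2 in hot acetate. The fallback separates C–C bond formation from the oxidation, setting out from 2 and 10:
- Redox-neutral hydroacylation ([RhCl(cod)]2, dppf, Na2CO3, toluene, 110 °C) should deliver the acyl group to the less hindered, CH2-bearing alkyne carbon and give the α-substituted 2'-hydroxychalcone F1.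
- Oxa-Michael closure (NaOAc, EtOH, 78 °C) would give the 3-substituted flavanone F2, as a racemic mixture of diastereomers.
- Dehydrogenation with DDQ in dioxane would return to 11.

**Step 8.** The hydrogen-bonded 5-hydroxyl may be alkylated too slowly, so that the propargylic electrophile decomposes first. The fallback forms the C6–C bond directly, setting out from 11:
- Iodination ortho to the free phenol (BnMe3N·ICl2, CaCO3, CH2Cl2/MeOH) would give the 6-iodoflavone F3.
- Stille coupling with tributyl(3-methylbut-2-enyl)stannane (Pd(PPh3)4, DMF, 70 °C) would rejoin the route at 15. Zerovalent palladium should add to the aryl C–I bond well before the hindered vinyl C–Br bond.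

**Step 11.** Acid may add the 5- or 7-hydroxyl across the prenyl double bond, or partly cleave a silyl ether, before both acetals are gone. The fallback moves the acid step ahead of the prenyl group, setting out from 13:
- The same acid treatment would give the diol propargyl ether F4. A tertiary propargylic aryl ether ionises far less readily than an acetal.
- Semi-hydrogenation under the conditions of step 9 would give the diol 1,1-dimethylallyl ether F5.
- Claisen rearrangement under the conditions of step 10 would rejoin the route at 16.

**Step 12.** Copper may be sequestered by the 5-hydroxy-4-keto chelate and the acidic 7-phenoxide, and oxidative addition to the tetrasubstituted C–Br bond may be slow, leaving time for silyl loss in hot carbonate. The fallback moves the closure from 16 to 17 onto palladium (Pd2(dba)3, t-BuXPhos, K3PO4, toluene, 90 °C). Zerovalent palladium inserts readily into hindered vinyl bromides, and the bulky biarylphosphine promotes C–O reductive elimination. This fallback makes no new compound (F0).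

**Step 13.** Condensation at the hindered C8 may be slow, and the hot ammonium salt may attack the enol ether. The fallback is the two-stage propargyl ether route, setting out from 17 and 12:
- Alkylation (K2CO3, KI, acetone, 56 °C) should occur only at the unchelated 7-hydroxyl and give the 7-O-(2-methylbut-3-yn-2-yl) ether F6.
- Heating in N,N-diethylaniline at 140 °C (propargyl Claisen shift to C8, [1,5]-hydrogen shift, 6π-electrocyclisation) would rejoin the route at 19.

## Further compounds

F1 | step 7 | (E)-4-bromo-1-[2,6-dihydroxy-4-(methoxymethoxy)phenyl]-2-{[2-(methoxymethoxy)-4,5-bis(triisopropylsilyloxy)phenyl]methylidene}-5-methylhex-4-en-1-one | O=C(c1c(O)cc(OCOC)cc1O)/C(CC(Br)=C(C)C)=C/c1cc(O[Si](C(C)C)(C(C)C)C(C)C)c(O[Si](C(C)C)(C(C)C)C(C)C)cc1OCOC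
F2 | step 7 | 3-(2-bromo-3-methylbut-2-en-1-yl)-5-hydroxy-7-(methoxymethoxy)-2-[2-(methoxymethoxy)-4,5-bis(triisopropylsilyloxy)phenyl]chroman-4-one (racemic, mixture of diastereomers) | O=C1C(CC(Br)=C(C)C)C(c2cc(O[Si](C(C)C)(C(C)C)C(C)C)c(O[Si](C(C)C)(C(C)C)C(C)C)cc2OCOC)Oc2cc(OCOC)cc(O)c12
F3 | step 8 | 6-iodo derivative of 11 | O=c1c(CC(Br)=C(C)C)c(-c2cc(O[Si](C(C)C)(C(C)C)C(C)C)c(O[Si](C(C)C)(C(C)C)C(C)C)cc2OCOC)oc2cc(OCOC)c(I)c(O)c12
F4 | step 11 | 3-(2-bromo-3-methylbut-2-en-1-yl)-7-hydroxy-2-[2-hydroxy-4,5-bis(triisopropylsilyloxy)phenyl]-5-[(2-methylbut-3-yn-2-yl)oxy]-4H-chromen-4-one | O=c1c(CC(Br)=C(C)C)c(-c2cc(O[Si](C(C)C)(C(C)C)C(C)C)c(O[Si](C(C)C)(C(C)C)C(C)C)cc2O)oc2cc(O)cc(OC(C)(C)C#C)c12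
F5 | step 11 | 3-(2-bromo-3-methylbut-2-en-1-yl)-7-hydroxy-2-[2-hydroxy-4,5-bis(triisopropylsilyloxy)phenyl]-5-[(2-methylbut-3-en-2-yl)oxy]-4H-chromen-4-one | O=c1c(CC(Br)=C(C)C)c(-c2cc(O[Si](C(C)C)(C(C)C)C(C)C)c(O[Si](C(C)C)(C(C)C)C(C)C)cc2O)oc2cc(O)cc(OC(C)(C)C=C)c12
F0 | step 12 | none | none
F6 | step 13 | 7-O-(2-methylbut-3-yn-2-yl) ether of 17 | CC(C)=CCc1c(OC(C)(C)C#C)cc2oc3c(c(=O)c2c1O)CC(=C(C)C)Oc1cc(O[Si](C(C)C)(C(C)C)C(C)C)c(O[Si](C(C)C)(C(C)C)C(C)C)cc1-3
A1 | alternative 1 | racemic isopropenyl allyl ether isomer of the target (oxepine closed, double bond not conjugated with oxygen) | CC(C)=CCc1c2c(c3oc4c(c(=O)c3c1O)CC(C(C)=C)Oc1cc(O)c(O)cc1-4)C=CC(C)(C)O2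
A2 | alternative 1 | racemic 3-(2-hydroxy-3-methylbut-3-enyl) flavone with a 3,4-dihydroxyphenyl ring B and complete ring A | CC(C)=CCc1c2c(c3oc(-c4ccc(O)c(O)c4)c(CC(O)C(C)=C)c(=O)c3c1O)C=CC(C)(C)O2
A3 | alternative 2 | tris(triisopropylsilyl) ether of the target | CC(C)=CCc1c2c(c3oc4c(c(=O)c3c1O[Si](C(C)C)(C(C)C)C(C)C)CC(=C(C)C)Oc1cc(O[Si](C(C)C)(C(C)C)C(C)C)c(O[Si](C(C)C)(C(C)C)C(C)C)cc1-4)C=CC(C)(C)O2
A4 | alternative 2 | racemic 4-aroyl-2-isopropylidene-benzoxepin-5-one (1,3-diketone) with a bromo-substituted, fully substituted ring A | CC(C)=CCc1c(O[Si](C(C)C)(C(C)C)C(C)C)c(C(=O)C3CC(=C(C)C)Oc4cc(O[Si](C(C)C)(C(C)C)C(C)C)c(O[Si](C(C)C)(C(C)C)C(C)C)cc4C3=O)c(Br)c2c1OC(C)(C)C=C2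
A5 | alternative 3 | 5-ethoxy-2-(3-methylbut-2-enyl)-3-(triisopropylsilyloxy)phenol | CC(C)=CCc1c(O)cc(OCC)cc1O[Si](C(C)C)(C(C)C)C(C)C
A6 | alternative 3 | 3-ethoxycyclobut-2-en-1-one | CCOC1=CC(=O)C1
A7 | alternative 3 | triisopropyl[(5-methylhex-4-en-1-yn-1-yl)oxy]silane | CC(C)=CCC#CO[Si](C(C)C)(C(C)C)C(C)C
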